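**Assumption:** the given SMILES has no stereocentre and no defined axis, so there is no enantiomer to control; the hindered aryl–naphthyl bond is left configurationally undefined, as drawn.

**Retrosynthetic overview**
1. Target 19 ⇐ tribenzyl ether 18 by global hydrogenolysis.
2. 18 ⇐ 2-(alk-1-ynyl)benzophenone 15. Key bond: the naphthol C–O bond, made when the ketone oxygen adds to the alkyne (isochromenylium); hydroxide return and aldol condensation then close the carbocycle (net isomerisation).
3. 15 ⇐ bromobenzophenone 10 + terminal alkyne 14 (Sonogashira).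
4. 10 ⇐ bromoaldehyde 5 (from syringaldehyde) + aryl Grignard from 4-bromo-3-methoxyphenol; 14 ⇐ zingerone.
5. Ring order: the three benzene rings (ring A syringyl, ring C resorcinol-derived, ring D vanillyl) are bought; ring B of the naphthalene is the only ring formed, in step 8.

**Route**

Step 1
Reactants: 1 syringaldehyde; 2 benzyl bromide
Product: 3 4-(benzyloxy)-3,5-dimethoxybenzaldehyde
Conditions: K2CO3, DMF, 60 °C
Reagents that add atoms: benzyl bromide, BrCc1ccccc1
Why: Williamson ether synthesis on an acidic para-formyl phenol; the benzyl ether survives every later step and leaves by hydrogenolysis.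

Step 2
Reactants: 3 4-(benzyloxy)-3,5-dimethoxybenzaldehyde; 4 N-bromosuccinimide
Product: 5 4-(benzyloxy)-2-bromo-3,5-dimethoxybenzaldehyde
Conditions: NBS (1.05 equiv), MeCN, 50 °C, dark
Reagents that add atoms: N-bromosuccinimide, O=C1CCC(=O)N1Br
Why: Electrophilic aromatic bromination; the two free ring positions are equivalent and ortho/para to methoxy groups, so one regioisomer forms (as with 3,4,5-trimethoxybenzaldehyde), and polar non-radical conditions spare the benzylic CH2.

Step 3
Reactants: 6 4-bromo-3-methoxyphenol; 2 benzyl bromide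
Product: 7 4-(benzyloxy)-1-bromo-2-methoxybenzene
Conditions: K2CO3, acetone, reflux
Reagents that add atoms: benzyl bromide, BrCc1ccccc1
Why: Williamson ether synthesis; it masks the phenol that would otherwise quench the Grignard reagent and, as a phenoxide, deactivate the ketone in step 8.

Step 4
Reactants: 7 4-(benzyloxy)-1-bromo-2-methoxybenzene; 5 4-(benzyloxy)-2-bromo-3,5-dimethoxybenzaldehyde
Product: 10 [4-(benzyloxy)-2-bromo-3,5-dimethoxyphenyl][4-(benzyloxy)-2-methoxyphenyl]methanone, via aryl Grignard reagent 8 (not isolated), via bromomagnesium alkoxide 9 (not isolated)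
Conditions: Mg, LiCl, THF, 25 °C (7 to 8, decanted from excess Mg); 5, THF, 0 °C → rt; then PhCHO (2 equiv), rt, 12 h; aq. NH4Cl
Reagents that add atoms: none
Why: Grignard addition to the aldehyde followed by in-flask magnesium-Oppenauer oxidation: racemic alkoxide 9 passes hydride to benzaldehyde through a six-membered transition state, driven by formation of the conjugated electron-rich diaryl ketone, so the transient stereocentre is erased and the aryl bromide of 5 is untouched.

Step 5
Reactants: 11 zingerone; 2 benzyl bromide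
Product: 12 4-[4-(benzyloxy)-3-methoxyphenyl]butan-2-one
Conditions: K2CO3, acetone, reflux
Reagents that add atoms: benzyl bromide, BrCc1ccccc1
Why: Williamson ether synthesis; carbonate is too weak to enolise the ketone, so only O-alkylation occurs.

Step 6
Reactants: 12 4-[4-(benzyloxy)-3-methoxyphenyl]butan-2-one
Product: 14 1-(benzyloxy)-4-(but-3-yn-1-yl)-2-methoxybenzene, via enol phosphate 13 (not isolated)
Conditions: LiN(i-Pr)2 (1.05 equiv), THF, −78 °C; ClP(O)(OEt)2, −78 °C → rt; then LiN(i-Pr)2 (2.3 equiv), −78 °C → rt; H2O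
Reagents that add atoms: none
Why: Negishi methyl ketone to terminal alkyne conversion: kinetic deprotonation at CH3, O-phosphorylation and amide-induced elimination, pulled forward by acetylide formation.

Step 7
Reactants: 10 [4-(benzyloxy)-2-bromo-3,5-dimethoxyphenyl][4-(benzyloxy)-2-methoxyphenyl]methanone; 14 1-(benzyloxy)-4-(but-3-yn-1-yl)-2-methoxybenzene
Product: 15 [4-(benzyloxy)-2-{4-[4-(benzyloxy)-3-methoxyphenyl]but-1-yn-1-yl}-3,5-dimethoxyphenyl][4-(benzyloxy)-2-methoxyphenyl]methanone
Conditions: PdCl2(MeCN)2 (3 mol%), XPhos (9 mol%), Cs2CO3, MeCN, 80 °C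
Reagents that add atoms: none
Why: Copper-free Sonogashira coupling; the bulky biarylphosphine allows oxidative addition into the di-ortho-substituted, electron-rich aryl bromide, and the ortho-aroyl group assists it.

Step 8
Reactants: 15 [4-(benzyloxy)-2-{4-[4-(benzyloxy)-3-methoxyphenyl]but-1-yn-1-yl}-3,5-dimethoxyphenyl][4-(benzyloxy)-2-methoxyphenyl]methanone
Product: 18 7-(benzyloxy)-4-[4-(benzyloxy)-2-methoxyphenyl]-3-[4-(benzyloxy)-3-methoxybenzyl]-6,8-dimethoxynaphthalen-2-ol, via isochromenylium cation 16 (not isolated), via diketone 17 (not isolated)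
Conditions: [Au2(μ-OH)(L)2]BF4 (2.5 mol%; L = 1,3-bis(2,6-diisopropylphenyl)imidazol-2-ylidene), 1,4-dioxane/H2O 9:1, 80 °C; then KOH (2 equiv), 90 °C, Ar; aq. HCl
Reagents that add atoms: none
Why: Proposed new method: a gold-hydroxide relay isomerisation of a 2-(alk-1-ynyl)benzophenone to a 2-naphthol by carbonyl-oxygen transposition; the digold hydroxide supplies both a cationic monovalent gold π-acid and LAu–OH, and π-activation of the alkyne lets the electron-rich benzophenone oxygen attack the distal alkyne carbon (6-endo-dig, favoured by formation of aromatic 16), which makes the future naphthol C–O bond; LAu–OH/water then returns hydroxide to the aryl-bearing C1 of 16, the pseudobase opens to diketone 17 and protodeauration closes the gold cycle; KOH enolises 17 at the CH2 next to the CH2Ar group, and intramolecular aldol addition to the diaryl ketone, E1cB dehydration and tautomerisation give the naphthol irreversibly, so water is used and returned and no stereocentre arises; the closest known reaction types are gold- or acid-induced cyclisation of 2-alkynylaryl ketones to 2-benzopyrylium salts (carbonyl-assisted alkyne hydration) and base-induced recyclisation of 3-alkyl-2-benzopyrylium salts to naphthols, which to my knowledge have not been merged into one isomerisation of alkyl-alkynyl benzophenones.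

Step 9
Reactants: 18 7-(benzyloxy)-4-[4-(benzyloxy)-2-methoxyphenyl]-3-[4-(benzyloxy)-3-methoxybenzyl]-6,8-dimethoxynaphthalen-2-ol
Product: 19 4-(4-hydroxy-2-methoxyphenyl)-3-(4-hydroxy-3-methoxybenzyl)-6,8-dimethoxynaphthalene-2,7-diol
Conditions: H2 (1 atm), 10% Pd/C, EtOAc/MeOH, rt
Reagents that add atoms: none
Why: Catalytic hydrogenolysis cleaves the three benzyl ethers; the naphthalene, the diarylmethane CH2 and the methyl ethers are inert at 1 atm and room temperature.

**Compound list**
1 | syringaldehyde (4-hydroxy-3,5-dimethoxybenzaldehyde) | COc1cc(C=O)cc(OC)c1O | starting material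
2 | benzyl bromide | BrCc1ccccc1 | starting material
3 | 4-(benzyloxy)-3,5-dimethoxybenzaldehyde | COc1cc(C=O)cc(OC)c1OCc1ccccc1 | intermediate
4 | N-bromosuccinimide | O=C1CCC(=O)N1Br | starting material
5 | 4-(benzyloxy)-2-bromo-3,5-dimethoxybenzaldehyde | COc1cc(C=O)c(Br)c(OC)c1OCc1ccccc1 | intermediate
6 | 4-bromo-3-methoxyphenol | COc1cc(O)ccc1Br | starting material
7 | 4-(benzyloxy)-1-bromo-2-methoxybenzene | COc1cc(OCc2ccccc2)ccc1Br | intermediate
8 | [4-(benzyloxy)-2-methoxyphenyl]magnesium bromide (LiCl complex) | COc1cc(OCc2ccccc2)ccc1[Mg]Br | intermediate (not isolated)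
9 | bromomagnesium [4-(benzyloxy)-2-bromo-3,5-dimethoxyphenyl][4-(benzyloxy)-2-methoxyphenyl]methanolate, racemic | COc1cc(OCc2ccccc2)ccc1C(O[Mg]Br)c1cc(OC)c(OCc2ccccc2)c(OC)c1Br | intermediate (not isolated)
10 | [4-(benzyloxy)-2-bromo-3,5-dimethoxyphenyl][4-(benzyloxy)-2-methoxyphenyl]methanone | COc1cc(OCc2ccccc2)ccc1C(=O)c1cc(OC)c(OCc2ccccc2)c(OC)c1Br | intermediate
11 | zingerone (4-(4-hydroxy-3-methoxyphenyl)butan-2-one) | CC(=O)CCc1ccc(O)c(OC)c1 | starting material
12 | 4-[4-(benzyloxy)-3-methoxyphenyl]butan-2-one | CC(=O)CCc1ccc(OCc2ccccc2)c(OC)c1 | intermediate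
13 | 4-[4-(benzyloxy)-3-methoxyphenyl]but-1-en-2-yl diethyl phosphate | C=C(CCc1ccc(OCc2ccccc2)c(OC)c1)OP(=O)(OCC)OCC | intermediate (not isolated)
14 | 1-(benzyloxy)-4-(but-3-yn-1-yl)-2-methoxybenzene | C#CCCc1ccc(OCc2ccccc2)c(OC)c1 | intermediate
15 | [4-(benzyloxy)-2-{4-[4-(benzyloxy)-3-methoxyphenyl]but-1-yn-1-yl}-3,5-dimethoxyphenyl][4-(benzyloxy)-2-methoxyphenyl]methanone | COc1cc(OCc2ccccc2)ccc1C(=O)c1cc(OC)c(OCc2ccccc2)c(OC)c1C#CCCc1ccc(OCc2ccccc2)c(OC)c1 | intermediate
16 | 6-(benzyloxy)-1-[4-(benzyloxy)-2-methoxyphenyl]-3-{2-[4-(benzyloxy)-3-methoxyphenyl]ethyl}-5,7-dimethoxyisochromenylium cation (counter-ion from the catalyst) | COc1cc(OCc2ccccc2)ccc1-c1[o+]c(CCc2ccc(OCc3ccccc3)c(OC)c2)cc2c(OC)c(OCc3ccccc3)c(OC)cc12 | intermediate (not isolated)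
17 | 1-{3-(benzyloxy)-6-[4-(benzyloxy)-2-methoxybenzoyl]-2,4-dimethoxyphenyl}-4-[4-(benzyloxy)-3-methoxyphenyl]butan-2-one | COc1cc(OCc2ccccc2)ccc1C(=O)c1cc(OC)c(OCc2ccccc2)c(OC)c1CC(=O)CCc1ccc(OCc2ccccc2)c(OC)c1 | intermediate (not isolated)
18 | 7-(benzyloxy)-4-[4-(benzyloxy)-2-methoxyphenyl]-3-[4-(benzyloxy)-3-methoxybenzyl]-6,8-dimethoxynaphthalen-2-ol | COc1cc(Cc2c(O)cc3c(OC)c(OCc4ccccc4)c(OC)cc3c2-c2ccc(OCc3ccccc3)cc2OC)ccc1OCc1ccccc1 | intermediate
19 | 4-(4-hydroxy-2-methoxyphenyl)-3-(4-hydroxy-3-methoxybenzyl)-6,8-dimethoxynaphthalene-2,7-diol (CNP0000246.0) | COc1cc(Cc2c(O)cc3c(OC)c(O)c(OC)cc3c2-c2ccc(O)cc2OC)ccc1O | target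

**Totals**
Total step count: 9. Longest linear sequence: 6 (steps 1, 2, 4, 7, 8, 9).

**Three steps most likely to fail**

Step 8 (the proposed new isomerisation). Risks are 5-exo attack of the ketone oxygen at the proximal alkyne carbon, a stalled isochromenylium, or a slow aldol onto the hindered diaryl ketone. The fallback uses known chemistry and builds diketone 17 by C–C coupling, with no alkyne. It sets out from 10, with 12 as partner. Ketone 12 is turned into its kinetic silyl enol ether {[4-(4-(benzyloxy)-3-methoxyphenyl)but-1-en-2-yl]oxy}trimethylsilane F1 (LiN(i-Pr)2, TMSCl, THF, −78 °C). F1 is α-arylated with 10 under fluoride activation (Pd(dba)2, P(t-Bu)3, ZnF2, CsF, DMF, 85 °C) to give 17, now isolated. Aldol condensation of 17 (KOH, EtOH/H2O, 80 °C) returns to the route at 18.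

Step 7 (Sonogashira on a di-ortho-substituted, electron-rich bromide). The fallback changes the order of bond formation and sets out from 5. Aldehyde 5 is coupled with 14 under classical conditions (PdCl2(PPh3)2, CuI, Et3N, DMF, 70 °C), which is well precedented for 2-bromo-3,4,5-trialkoxybenzaldehydes, to give 4-(benzyloxy)-2-{4-[4-(benzyloxy)-3-methoxyphenyl]but-1-yn-1-yl}-3,5-dimethoxybenzaldehyde F2. Grignard reagent 8 is added (THF, 0 °C) to give the racemic carbinol [4-(benzyloxy)-2-{4-[4-(benzyloxy)-3-methoxyphenyl]but-1-yn-1-yl}-3,5-dimethoxyphenyl][4-(benzyloxy)-2-methoxyphenyl]methanol F3. Oxidation with Dess–Martin periodinane (CH2Cl2, rt) returns to the route at 15.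

Step 4 (one-flask Grignard addition and Oppenauer hydride transfer on a hindered alkoxide). The fallback replaces the redox step by an acyl-level electrophile and sets out from 5. The aldehyde is converted to 4-(benzyloxy)-2-bromo-3,5-dimethoxybenzonitrile F4 (I2, aq. NH3, THF, rt). Grignard reagent 8 is added (CuBr cat., THF, 60 °C) to give, as its N-magnesium salt, the ketimine [4-(benzyloxy)-2-bromo-3,5-dimethoxyphenyl][4-(benzyloxy)-2-methoxyphenyl]methanimine F5. Hydrolysis (2 M HCl, 60 °C) returns to the route at 10.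

**Further compounds**
F1 | step 8 | {[4-(4-(benzyloxy)-3-methoxyphenyl)but-1-en-2-yl]oxy}trimethylsilane | C=C(CCc1ccc(OCc2ccccc2)c(OC)c1)O[Si](C)(C)C
F2 | step 7 | 4-(benzyloxy)-2-{4-[4-(benzyloxy)-3-methoxyphenyl]but-1-yn-1-yl}-3,5-dimethoxybenzaldehyde | COc1cc(C=O)c(C#CCCc2ccc(OCc3ccccc3)c(OC)c2)c(OC)c1OCc1ccccc1
F3 | step 7 | [4-(benzyloxy)-2-{4-[4-(benzyloxy)-3-methoxyphenyl]but-1-yn-1-yl}-3,5-dimethoxyphenyl][4-(benzyloxy)-2-methoxyphenyl]methanol, racemic | COc1cc(OCc2ccccc2)ccc1C(O)c1cc(OC)c(OCc2ccccc2)c(OC)c1C#CCCc1ccc(OCc2ccccc2)c(OC)c1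
F4 | step 4 | 4-(benzyloxy)-2-bromo-3,5-dimethoxybenzonitrile | COc1cc(C#N)c(Br)c(OC)c1OCc1ccccc1
F5 | step 4 | [4-(benzyloxy)-2-bromo-3,5-dimethoxyphenyl][4-(benzyloxy)-2-methoxyphenyl]methanimine | COc1cc(OCc2ccccc2)ccc1C(=N)c1cc(OC)c(OCc2ccccc2)c(OC)c1Br
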